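The plan rests on cutting the lactone at its aryl–oxygen bond, C8a–O1, which lies next to the C2 carbonyl in the six-membered dihydrocoumarin ring; taking that oxygen out contracts the ring to the five-membered ketone of a 3-phenylindan-1-one. In the forward sense a Baeyer–Villiger oxidation inserts oxygen between the arene carbon and the carbonyl in one operation, fixing where the lactone sits while the C3 stereocentre (C4 of the target) is carried through untouched. The substrate is (R)-7-bromo-4,6-dimethoxy-3-phenylindan-1-one, made by rhodium-catalysed asymmetric isomerisation of a propargylic alcohol; its bromine later becomes the C8 benzoyl group, and the C6 prenyl group is added last by a Claisen shift.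

Key step: step 4

Assumption: (R)-BINAP is taken to lead to the (R)-indanone in step 3; if a trial run shows the opposite sense of induction, (S)-BINAP is used and nothing else changes.

Step 1
Reactants: 1 3,5-dimethoxybenzaldehyde
Product: 2 2-bromo-3,5-dimethoxybenzaldehyde
Conditions: NBS (1.05 equiv), MeCN, 0 °C to rt
Reagents that add atoms: N-bromosuccinimide, O=C1CCC(=O)N1Br
Why: Electrophilic aromatic bromination, in which the position ortho to one methoxy group and para to the other should be attacked in preference to the more crowded site between the two methoxy groups, so one bromine enters at C2.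

Step 2
Reactants: 2 2-bromo-3,5-dimethoxybenzaldehyde; 3 phenylacetylene
Product: 6 rac-1-(2-bromo-3,5-dimethoxyphenyl)-3-phenylprop-2-yn-1-ol, via lithium phenylacetylide 4 (not isolated), via lithium propargylic alkoxide 5 (not isolated)
Conditions: 3 (1.2 equiv), n-BuLi (1.1 equiv), THF, −78 °C; then 2, −78 to 0 °C; H2O
Reagents that add atoms: none
Why: 1,2-Addition of a lithium acetylide to an aldehyde; with the alkyne in slight excess over n-BuLi no alkyllithium remains to exchange with the aryl bromide, and the racemic carbinol centre does not matter because step 3 erases it.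

Step 3
Reactants: 6 rac-1-(2-bromo-3,5-dimethoxyphenyl)-3-phenylprop-2-yn-1-ol
Product: 8 (R)-7-bromo-4,6-dimethoxy-3-phenylindan-1-one, via rhodium-bound ynone 7 (not isolated)
Conditions: [Rh(OH)(cod)]2 (2.5 mol%), (R)-BINAP (6 mol%), THF, 60 °C
Reagents that add atoms: none
Why: Rhodium-catalysed redox isomerisation of an α-arylpropargyl alcohol to a 3-substituted indan-1-one: β-hydride elimination from the rhodium alkoxide gives coordinated ynone 7 and a rhodium hydride, syn-hydrorhodation and a 1,4-rhodium shift move the metal to the only ortho carbon that carries hydrogen, and intramolecular 1,4-addition of this aryl–rhodium to the enone closes the five-membered ring and sets C3, with the enone face chosen by the chiral bisphosphine.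

Step 4
Reactants: 8 (R)-7-bromo-4,6-dimethoxy-3-phenylindan-1-one
Product: 10 (R)-8-bromo-5,7-dimethoxy-4-phenylchroman-2-one, via peroxyhemiketal adduct 9 (not isolated)
Conditions: mCPBA (1.5 equiv), TsOH·H2O (0.2 equiv), CH2Cl2, 0 °C to rt, dark
Reagents that add atoms: 3-chloroperoxybenzoic acid (mCPBA), O=C(OO)c1cccc(Cl)c1
Why: Baeyer–Villiger oxidation: the acid-activated ketone adds the peracid to give adduct 9, whose aryl carbon C7a shifts to the proximal oxygen as 3-chlorobenzoate leaves. The closest known reaction type is the peracid oxidation of 1-indanones, 3-aryl ones included, to 3,4-dihydrocoumarins. The six-membered lactone arises by ring expansion and not by cyclisation: a concerted 1,2-shift inserts oxygen into the C7a–C1 bond of the five-membered ring. No stereocentre is created, and C3 has no part in the reaction and no enolisable or ionisable path to it exists, so it becomes C4 with its configuration intact. The step needs aryl over methylene migration; in the fused adduct the peroxy oxygen stands above the arene plane in line with the p-orbital at C7a, the C7 bromine crowds the rotamer that would place the O–O bond anti to C1–C2, and the acid catalyst raises the cationic character that favours the sp2 carbon. It also needs chemoselectivity, which should follow because this is the only carbonyl group, no alkene is present yet, the phenols are methyl ethers, and the acyl and bromo substituents damp electrophilic hydroxylation of the ring.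

Step 5
Reactants: 10 (R)-8-bromo-5,7-dimethoxy-4-phenylchroman-2-one; 11 phenylboronic acid
Product: 12 (R)-8-benzoyl-5,7-dimethoxy-4-phenylchroman-2-one
Conditions: 11 (1.5 equiv), CO (5 bar), Pd(OAc)2 (2 mol%), di(1-adamantyl)-n-butylphosphine (6 mol%), TMEDA (1.5 equiv), toluene, 100 °C
Reagents that add atoms: carbon monoxide, [C-]#[O+]
Why: Carbonylative Suzuki–Miyaura coupling, in which zerovalent palladium inserts into the C8–Br bond, CO insertion gives an acylpalladium that transmetallates with the boronic acid and reductively eliminates the diaryl ketone; the anhydrous amine base spares the aryl lactone, which with O5 still methylated could in any case only re-close onto O1.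

Step 6
Reactants: 12 (R)-8-benzoyl-5,7-dimethoxy-4-phenylchroman-2-one
Product: 14 (R)-8-benzoyl-5,7-dihydroxy-4-phenylchroman-2-one, via bis(dibromoboryl) ether 13 (not isolated)
Conditions: BBr3 (5 equiv), CH2Cl2, −78 °C to rt; then H2O, 0 °C
Reagents that add atoms: none
Why: Boron tribromide cleavage of aryl methyl ethers, in which bromide attacks the methyl group of each boron-coordinated ether to give borate 13, hydrolysed by the cold quench; the aryl ester lactone, the diaryl ketone and C4 (no acidic hydrogen, no leaving group) are expected to persist.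

Step 7
Reactants: 14 (R)-8-benzoyl-5,7-dihydroxy-4-phenylchroman-2-one; 15 3-chloro-3-methylbut-1-yne
Product: 16 (R)-8-benzoyl-7-hydroxy-5-[(2-methylbut-3-yn-2-yl)oxy]-4-phenylchroman-2-one
Conditions: 15 (1.5 equiv), DBU (1.5 equiv), CuCl2·2H2O (1 mol%), MeCN, 0 °C
Reagents that add atoms: none
Why: Copper-catalysed propargylic etherification of a phenol by a tertiary propargyl chloride; the 5-OH, para to the benzoyl group and free of hydrogen bonding, should be deprotonated and alkylated, whereas the 7-OH is held in a hydrogen bond to the C8 ketone, so the ether should form at O5.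

Step 8
Reactants: 16 (R)-8-benzoyl-7-hydroxy-5-[(2-methylbut-3-yn-2-yl)oxy]-4-phenylchroman-2-one
Product: 17 (R)-8-benzoyl-7-hydroxy-5-[(2-methylbut-3-en-2-yl)oxy]-4-phenylchroman-2-one
Conditions: H2 (1 atm), Pd/CaCO3 poisoned with Pb(OAc)2 (Lindlar catalyst), quinoline, EtOAc, rt
Reagents that add atoms: none
Why: Lindlar semihydrogenation, in which the lead-poisoned palladium should reduce the terminal alkyne to the alkene and stop there, leaving the diaryl ketone, the lactone and the tertiary C–O bond alone.

Step 9
Reactants: 17 (R)-8-benzoyl-7-hydroxy-5-[(2-methylbut-3-en-2-yl)oxy]-4-phenylchroman-2-one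
Product: 19 (R)-8-benzoyl-5,7-dihydroxy-6-(3-methylbut-2-en-1-yl)-4-phenylchroman-2-one (CNP0337570.1), via cyclohexadienone 18 (not isolated)
Conditions: toluene, 110 °C, sealed tube, base-washed glassware
Reagents that add atoms: none
Why: Aromatic Claisen rearrangement, in which the [3,3]-sigmatropic shift of the 1,1-dimethylallyl aryl ether joins the allyl terminus to C6, the only ortho carbon bearing hydrogen (C4a is fully substituted), and dienone 18 tautomerises to the 5-phenol carrying the prenyl group; neutral thermal conditions should leave the lactone and C4 untouched.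

Compound list
1 | 3,5-dimethoxybenzaldehyde | COc1cc(C=O)cc(OC)c1 | starting material
2 | 2-bromo-3,5-dimethoxybenzaldehyde | COc1cc(C=O)c(Br)c(OC)c1 | intermediate
3 | phenylacetylene | C#Cc1ccccc1 | starting material
4 | lithium phenylacetylide | [Li]C#Cc1ccccc1 | intermediate
5 | lithium rac-1-(2-bromo-3,5-dimethoxyphenyl)-3-phenylprop-2-yn-1-olate | [Li+].[O-]C(C#Cc1ccccc1)c1cc(OC)cc(OC)c1Br | intermediate
6 | rac-1-(2-bromo-3,5-dimethoxyphenyl)-3-phenylprop-2-yn-1-ol | OC(C#Cc1ccccc1)c1cc(OC)cc(OC)c1Br | intermediate
7 | 1-(2-bromo-3,5-dimethoxyphenyl)-3-phenylprop-2-yn-1-one (held on rhodium) | O=C(C#Cc1ccccc1)c1cc(OC)cc(OC)c1Br | intermediate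
8 | (R)-7-bromo-4,6-dimethoxy-3-phenylindan-1-one | O=C1C[C@H](c2ccccc2)c2c(OC)cc(OC)c(Br)c12 | intermediate
9 | (3R)-7-bromo-1-hydroxy-4,6-dimethoxy-3-phenylindan-1-yl 3-chloroperoxybenzoate (both C1 epimers) | OC1(OOC(=O)c2cccc(Cl)c2)C[C@H](c2ccccc2)c2c(OC)cc(OC)c(Br)c12 | intermediate
10 | (R)-8-bromo-5,7-dimethoxy-4-phenylchroman-2-one | O=C1C[C@H](c2ccccc2)c2c(OC)cc(OC)c(Br)c2O1 | intermediate
11 | phenylboronic acid | OB(O)c1ccccc1 | starting material
12 | (R)-8-benzoyl-5,7-dimethoxy-4-phenylchroman-2-one | O=C1C[C@H](c2ccccc2)c2c(OC)cc(OC)c(C(=O)c3ccccc3)c2O1 | intermediate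
13 | (R)-8-benzoyl-5,7-bis(dibromoboryloxy)-4-phenylchroman-2-one | O=C1C[C@H](c2ccccc2)c2c(OB(Br)Br)cc(OB(Br)Br)c(C(=O)c3ccccc3)c2O1 | intermediate
14 | (R)-8-benzoyl-5,7-dihydroxy-4-phenylchroman-2-one | O=C1C[C@H](c2ccccc2)c2c(O)cc(O)c(C(=O)c3ccccc3)c2O1 | intermediate
15 | 3-chloro-3-methylbut-1-yne | CC(C)(Cl)C#C | starting material
16 | (R)-8-benzoyl-7-hydroxy-5-[(2-methylbut-3-yn-2-yl)oxy]-4-phenylchroman-2-one | O=C1C[C@H](c2ccccc2)c2c(OC(C)(C)C#C)cc(O)c(C(=O)c3ccccc3)c2O1 | intermediate
17 | (R)-8-benzoyl-7-hydroxy-5-[(2-methylbut-3-en-2-yl)oxy]-4-phenylchroman-2-one | O=C1C[C@H](c2ccccc2)c2c(OC(C)(C)C=C)cc(O)c(C(=O)c3ccccc3)c2O1 | intermediate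
18 | (4R)-8-benzoyl-7-hydroxy-6-(3-methylbut-2-en-1-yl)-4-phenyl-4,6-dihydro-3H-chromene-2,5-dione (both C6 epimers) | CC(C)=CCC1C(O)=C(C(=O)c2ccccc2)C2=C(C1=O)[C@@H](c1ccccc1)CC(=O)O2 | intermediate
19 | (R)-8-benzoyl-5,7-dihydroxy-6-(3-methylbut-2-en-1-yl)-4-phenylchroman-2-one | CC(C)=CCc1c(O)c(C(=O)c2ccccc2)c2c(c1O)[C@@H](c1ccccc1)CC(=O)O2 | target

Total step count: 9. Longest linear sequence: 9 steps (1 to 19); compounds 3, 11 and 15 enter as purchased reagents.

Steps most likely to fail

Step 4. The migrating arene is only weakly donating (both methoxy groups are meta to C7a, bromine is ortho), so migration of the C2 methylene could compete, peracid addition to the hindered ketone could stall, or the ring could be hydroxylated. The fallback leaves from indanone 8 and gives the migrating carbon an ortho oxygen donor before the oxidation. Miyaura borylation of the C7 bromide (B2pin2, Pd(dppf)Cl2, KOAc, dioxane, 80 °C) should give (R)-4,6-dimethoxy-3-phenyl-7-(4,4,5,5-tetramethyl-1,3,2-dioxaborolan-2-yl)indan-1-one F1. Oxidation of the C–B bond (NaBO3·4H2O, THF/H2O, rt) should give (R)-7-hydroxy-4,6-dimethoxy-3-phenylindan-1-one F2. With a hydroxyl ortho to C7a, peracid oxidation (mCPBA, CH2Cl2, 0 °C; a Dakin-type Baeyer–Villiger) is strongly biased toward the aryl shift and should give (R)-8-hydroxy-5,7-dimethoxy-4-phenylchroman-2-one F3. Triflation (Tf2O, pyridine, CH2Cl2, 0 °C) would give (R)-5,7-dimethoxy-2-oxo-4-phenylchroman-8-yl trifluoromethanesulfonate F4. Carbonylative Suzuki–Miyaura coupling of this triflate with phenylboronic acid 11 (CO 1 atm, Pd(dppf)Cl2, K2CO3, anisole, 80 °C) returns to the route at ketone 12.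

Step 3. The two antipodes of the alcohol may turn over at unequal rates, the facial selectivity of the ring-closing 1,4-addition may be insufficient, or the alkenyl-rhodium may be protonated before the 1,4-shift, giving simple redox isomerisation without ring closure. The fallback leaves from bromoaldehyde 2. A second bromination (Br2, AcOH, rt) should enter at C6 and give 2,6-dibromo-3,5-dimethoxybenzaldehyde F5. A single Suzuki–Miyaura coupling with (1-phenylvinyl)boronic acid (1.0 equiv, Pd(OAc)2, SPhos, K3PO4, toluene/H2O, 60 °C) would give 2-bromo-3,5-dimethoxy-6-(1-phenylvinyl)benzaldehyde F6; the two bromines are equivalent, so only the extent of coupling has to be controlled. Enantioselective intramolecular alkene hydroacylation with a cationic rhodium–BINAP catalyst ([Rh(nbd)2]BF4, BINAP, activated with H2; CH2Cl2, rt) would then close the five-membered ketone and set C3 by hydride delivery to one alkene face, returning to the route at indanone 8.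

Step 5. At the crowded, electron-rich C8–Br bond, oxidative addition may stall, direct transmetallation may outrun CO insertion, or hydrodebromination may take over. The fallback leaves from bromide 10 and separates C–C bond formation from introduction of the carbonyl oxygen. Suzuki–Miyaura coupling with (1-phenylvinyl)boronic acid (Pd(OAc)2, SPhos, anhydrous K3PO4, toluene, 90 °C) should give (R)-5,7-dimethoxy-4-phenyl-8-(1-phenylvinyl)chroman-2-one F7. Lemieux–Johnson cleavage of the 1,1-diarylethene (OsO4 cat., NaIO4, 2,6-lutidine, dioxane/H2O, rt) returns to the route at ketone 12.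

Further compounds
F1 | step 4 | (R)-4,6-dimethoxy-3-phenyl-7-(4,4,5,5-tetramethyl-1,3,2-dioxaborolan-2-yl)indan-1-one | O=C1C[C@H](c2ccccc2)c2c(OC)cc(OC)c(B3OC(C)(C)C(C)(C)O3)c12
F2 | step 4 | (R)-7-hydroxy-4,6-dimethoxy-3-phenylindan-1-one | O=C1C[C@H](c2ccccc2)c2c(OC)cc(OC)c(O)c12
F3 | step 4 | (R)-8-hydroxy-5,7-dimethoxy-4-phenylchroman-2-one | O=C1C[C@H](c2ccccc2)c2c(OC)cc(OC)c(O)c2O1
F4 | step 4 | (R)-5,7-dimethoxy-2-oxo-4-phenylchroman-8-yl trifluoromethanesulfonate | O=C1C[C@H](c2ccccc2)c2c(OC)cc(OC)c(OS(=O)(=O)C(F)(F)F)c2O1
F5 | step 3 | 2,6-dibromo-3,5-dimethoxybenzaldehyde | COc1cc(OC)c(Br)c(C=O)c1Br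
F6 | step 3 | 2-bromo-3,5-dimethoxy-6-(1-phenylvinyl)benzaldehyde | COc1cc(OC)c(C(=C)c2ccccc2)c(C=O)c1Br
F7 | step 5 | (R)-5,7-dimethoxy-4-phenyl-8-(1-phenylvinyl)chroman-2-one | O=C1C[C@H](c2ccccc2)c2c(OC)cc(OC)c(C(=C)c3ccccc3)c2O1
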